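## The problem

- **Numbering.** Cembrane numbering is used. C1 is the ring-fusion carbon that carries C15, C2 is the lactone carbinol, and C3–C4 is the epoxide (C4 bears methyl C18). C7=C8 and C11=C12 are the two E-trisubstituted alkenes and C14 is the acetoxy carbon. C15(=C17H2)–C16(=O)–O2 is the acrylate arm that closes ring B, the γ-lactone, on ring A, the 14-membered carbocycle.
- **Stereocentres.** The five stereocentres are contiguous: 14S, 1R, 2S, 3R, 4R. In the extended chain C13–C14–C1–C2–C3 the substituents O14, C15, O2 and O3 all lie on the same side. Ring B is therefore trans-fused, and the epoxy-carbinol pair C2/C3 is threo.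
- **The threo pair.** Additions to α,β-epoxy aldehydes and reductions of epoxy ketones do not favour the threo relation. It arises best when a free C2–OH directs epoxidation of C3=C4 under 1,3-allylic strain from C18. O2 should therefore not be acylated too early.
- **C14.** It is a plain CH2 in any regular isoprenoid chain and has no activating neighbour. O14 and O2 are both γ to C16, so a free 2,14-diol ester can close the wrong lactone.
- **Sensitive groups.** The exocyclic methylene lactone is a Michael acceptor and isomerises to the endocyclic butenolide. The trisubstituted epoxide is acid-labile, and the skipped and 1,5-diene units are also fragile.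
- **Feature that makes the key step possible.** C2 is flanked on both sides by a carbon pair at the oxidation level of an epoxidised E-alkene. C3/C4 is still an epoxide. C1/C14 is an epoxide that has been opened by carbon at C1. Removing ring B and these oxygens leaves a cyclic divinyl carbinol, 10, whose only stereocentre is C2. In 10 the pair C14–C1 is a two-carbon alkyne insert between the farnesyl terminus C13 and the farnesyl head C2.

## Retrosynthesis

**15 to 14 (cut O14–acetyl, with inversion at C14).**
- Anti opening of an E-derived epoxide necessarily leaves O14 anti to C15, whereas the target has them syn. The acetate is therefore introduced by an invertive substitution on the 14R alcohol 14.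
- This adds no step, because acetylation is needed in any case.
- In 14 the 14R configuration also guards ring B, since translactonisation to O14 would give a cis-fused lactone.
- The forward reaction must favour SN2 over elimination.

**14 to 12 and 11 (cut C1–C15 and C15=C17, which removes ring B).**
- An external nucleophile would attack the C1–C14 epoxide at C14, away from the inductively deactivating C2–O. The nucleophilic carbon is therefore tethered to O2 as a phosphonoacetyl group in 12.
- From O2 only C1 can be reached in a 5-exo closure that leads to a trans-fused lactone.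
- The same phosphonate then delivers C17 by olefination of a one-carbon aldehyde.
- The precursor 11 has no ring B and no Michael acceptor.

**11 to 10 (cut four C–O bonds).**
- Both epoxides flank one carbinol, so one tartrate enantiomer can address both alkenes.
- Cutting only one epoxide here would leave the other to be made without a directing group, among three similar alkenes.
- 10 has one stereocentre where 11 has five.
- The forward reaction must give erythro at C1/C14 and threo at C3/C4, and must leave C7=C8 and C11=C12 untouched.

**10 to 7 (cut C1–C2, the ring closure and key step).**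
- The bond joins an E-alkenyl carbon to an allylic carbinol. This is the retron of a catalytic asymmetric alkenylzinc addition to an enal.
- Cutting at C2–C3 would require a stereodefined trisubstituted alkenyl metal. Cutting at C13–C14 would create no stereocentre.
- The precursor 7 is acyclic and achiral, and carries only an enal and a terminal alkyne.
- The forward reaction must close a 14-membered ring and set 2S under catalyst control alone.

**7 to 4 to 1 (cut C13–C14).**
- The skipped enyne is the product of an allyl–alkynyl coupling.
- C2–C13 with the three methyl groups and three E-alkenes (two kept in the target, one to become the epoxide) map directly onto farnesol 1.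
- The E-terminal methyl of 1 becomes C13 by allylic oxidation (3) and bromination (4).
- No alkene geometry has to be created anywhere in the route except C1=C14, which hydroboration fixes.

## Roads not taken

**Alternative 1:** cut C1–C2 together with O2–C16, the most obvious plan.
- Forward key step: intramolecular Barbier or Nozaki–Hiyama allylation of the epoxy aldehyde by the (Z)-2-(bromomethyl)enoate in A1, followed by lactonisation.
- A1 needs C3, C4 and C14 set by unrelated asymmetric steps on an acyclic chain, and the chain C13–C14–C1 must be built carbon by carbon.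
- The closure creates C2 next to the epoxide, where the polar Felkin bias points to the erythro isomer, and O2 is acylated before it could direct anything.
- The C1/C2 relation depends on an allyl-metal geometry that is not fixed.
- The allyl metal carries the C14 silyloxy group in a position open to 1,4-elimination.
- The chosen plan closes the ring on an achiral precursor and lets C2–OH control everything else.

**Alternative 2:** cut C11=C12 (or C7=C8).
- Forward key step: ring-closing metathesis of A2 with a second-generation Grubbs catalyst.
- A trisubstituted alkene in a 14-membered ring forms without reliable E/Z control.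
- The methylene lactone and the 1,1-disubstituted partner are poor and competing substrates.
- All five stereocentres and both sensitive rings must be in place before the riskiest step.
- The ready-made E-alkenes of farnesol go unused.

**Alternative 3:** cut C14–C1 with ring B already in place.
- Forward key step: intramolecular allyl transfer from the 3-(bromomethyl)butenolide of A3 to the C14 aldehyde. A chair transition state would set C1 and C14 correctly.
- A3 needs a one-carbon homologation of the farnesyl terminus to a β,γ-unsaturated aldehyde that isomerises easily.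
- It also needs a separate construction of the butenolide.
- The butenolide has a γ-hydrogen at C2 whose removal opens the adjacent epoxide.
- The run-up is about twice as long as that to 7, which obtains C14 and C1 in one coupling.

Key step: step 7

Remark: (2E,6E)-farnesol is taken as the commercial single isomer.

## Route

Step 1
Reactants: 1 (2E,6E)-farnesol
Product: 2 (2E,6E)-farnesyl tert-butyldimethylsilyl ether
Conditions: TBSCl, imidazole, CH2Cl2, 0 °C → rt
Reagents that add atoms: tert-butyldimethylsilyl chloride, CC(C)(C)[Si](C)(C)Cl
Why: Standard silylation of a primary allylic alcohol. The ether blocks the C2 terminus during allylic oxidation and tolerates the Appel and Grignard steps.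

Step 2
Reactants: 2 (2E,6E)-farnesyl tert-butyldimethylsilyl ether
Product: 3 (2E,6E,10E)-12-[(tert-butyldimethylsilyl)oxy]-2,6,10-trimethyldodeca-2,6,10-trien-1-ol
Conditions: SeO2 (10 mol %), salicylic acid (10 mol %), t-BuOOH, CH2Cl2, 0 °C → rt
Reagents that add atoms: tert-butyl hydroperoxide, CC(C)(C)OO
Why: Catalytic SeO2 allylic oxidation (ene reaction followed by a [2,3]-sigmatropic shift) attacks the terminal, least hindered trisubstituted alkene and oxidises its E-methyl group. C13 is thus functionalised and the E geometry of C11=C12 is kept.

Step 3
Reactants: 3 (2E,6E,10E)-12-[(tert-butyldimethylsilyl)oxy]-2,6,10-trimethyldodeca-2,6,10-trien-1-ol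
Product: 4 (2E,6E,10E)-12-bromo-3,7,11-trimethyldodeca-2,6,10-trienyl tert-butyldimethylsilyl ether
Conditions: CBr4, PPh3, CH2Cl2, −20 → 0 °C
Reagents that add atoms: carbon tetrabromide, BrC(Br)(Br)Br
Why: Appel bromination under neutral conditions converts the primary allylic alcohol by SN2, without allylic transposition and without loss of the silyl ether.

Step 4
Reactants: 4 (2E,6E,10E)-12-bromo-3,7,11-trimethyldodeca-2,6,10-trienyl tert-butyldimethylsilyl ether
Product: 5 (2E,6E,10E)-3,7,11-trimethyltetradeca-2,6,10-trien-13-ynyl tert-butyldimethylsilyl ether
Conditions: HC≡CMgBr (3 equiv), CuI (10 mol %), THF, 0 °C → rt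
Reagents that add atoms: ethynylmagnesium bromide, C#C[Mg]Br
Why: Copper-catalysed alkynyl–allyl coupling to a skipped enyne. The primary carbon C13 is attacked directly because the SN2' position C11 is the more hindered one. One step brings in both C14 and C1.

Step 5
Reactants: 5 (2E,6E,10E)-3,7,11-trimethyltetradeca-2,6,10-trien-13-ynyl tert-butyldimethylsilyl ether
Product: 6 (2E,6E,10E)-3,7,11-trimethyltetradeca-2,6,10-trien-13-yn-1-ol
Conditions: TBAF, THF, 0 °C → rt
Reagents that add atoms: none
Why: Fluoride desilylation of a primary silyl ether. The conditions are too mild to isomerise the 1,4-enyne.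

Step 6
Reactants: 6 (2E,6E,10E)-3,7,11-trimethyltetradeca-2,6,10-trien-13-yn-1-ol
Product: 7 (2E,6E,10E)-3,7,11-trimethyltetradeca-2,6,10-trien-13-ynal
Conditions: MnO2 (20 equiv), CH2Cl2, rt
Reagents that add atoms: none
Why: MnO2 oxidation of an allylic alcohol to the enal, neutral and without E/Z isomerisation of C3=C4. Alkyne and isolated alkenes are inert.

Step 7
Reactants: 7 (2E,6E,10E)-3,7,11-trimethyltetradeca-2,6,10-trien-13-ynal
Product: 10 (1S,2E,6E,10E,13E)-3,7,11-trimethylcyclotetradeca-2,6,10,13-tetraen-1-ol (2S in cembrane numbering), via alkenyldicyclohexylborane 8 (not isolated), via alkenylethylzinc 9 (not isolated)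
Conditions: Cy2BH (1.0 equiv), hexane, 0 °C; slow addition (6 h) to Et2Zn (2 equiv), (−)-MIB (10 mol %), hexane, 0 °C, final 5 mM; aq NH4Cl
Reagents that add atoms: none
Why: Dicyclohexylborane adds syn and anti-Markovnikov to the terminal alkyne of 7 much faster than it touches the conjugated aldehyde or the trisubstituted alkenes, giving the (E)-alkenylborane 8; boron–zinc exchange with Et2Zn then gives 9, whose alkenyl group is transferred in preference to ethyl. The zinc amino-alkoxide of (−)-MIB binds the aldehyde and 9 in the usual bimetallic six-membered transition state and delivers C1 to the Si face of C2=O, so the only new stereocentre is set as 2S under pure catalyst control, 7 being achiral. The closest known reaction type is the amino-alcohol-catalysed asymmetric addition of alkenylzinc reagents made by hydroboration and transmetalation, known intramolecularly on ω-alkynals for 15-membered carbocycles and intermolecularly on β,β-disubstituted enals. Ring A closes in the 14-exo-trig mode, with C1 attacking the carbonyl carbon and O2 staying outside the ring. The step needs 1,2- over 1,4-addition, alkenyl over ethyl transfer, and cyclisation over oligomerisation. The first two are inherent to ligand-accelerated zinc chemistry; the third is secured by slow addition of 8, so that 9 never accumulates, and by the three E-alkenes, which remove rotors from the chain. The E geometry of C1=C14 follows from syn hydroboration and is retained through both metal exchanges.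

Step 8
Reactants: 10 (1S,2E,6E,10E,13E)-3,7,11-trimethylcyclotetradeca-2,6,10,13-tetraen-1-ol
Product: 11 (1R,2S,3R,4R,14R)-1,14:3,4-bis-epoxy alcohol (cembrane numbering; 7E,11E)
Conditions: Ti(OiPr)4 (20 mol %), D-(−)-DIPT (24 mol %), t-BuOOH (3 equiv), 4 Å MS, CH2Cl2, −20 °C
Reagents that add atoms: tert-butyl hydroperoxide, CC(C)(C)OO
Why: Sharpless asymmetric epoxidation, used twice on one carbinol; the D-(−)-tartrate catalyst has the facial preference that gives (1R,14R) and (3R,4R). For C1=C14 the 2S carbinol is the fast-reacting partner and gives the erythro epoxide; for C3=C4 the same face is the one favoured by 1,3-allylic strain between C18 and the C1 side (threo), so reagent and substrate agree on the face although the rate is lower. C7=C8 and C11=C12 are not held on titanium and stay untouched.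

Step 9
Reactants: 11 (1R,2S,3R,4R,14R)-1,14:3,4-bis-epoxy alcohol
Product: 12 O2-(diethylphosphonoacetyl) ester of 11
Conditions: (EtO)2P(O)CH2CO2H, DCC, DMAP (10 mol %), CH2Cl2, 0 °C → rt
Reagents that add atoms: diethylphosphonoacetic acid, OC(=O)CP(=O)(OCC)OCC
Why: Steglich esterification under near-neutral conditions, so that neither epoxide opens and no Payne rearrangement of the epoxy carbinol can start. C2 is not touched.

Step 10
Reactants: 12 O2-(diethylphosphonoacetyl) ester of 11
Product: 14 (1R,2S,3R,4R,14R)-14-hydroxy-3,4-epoxycembra-7E,11E,15(17)-trien-16,2-olide, via phosphono lactone 13 (not isolated)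
Conditions: LiHMDS (1.05 equiv), LiCl (5 equiv), THF, 0 → 45 °C; then (CH2O)n, 0 °C → rt
Reagents that add atoms: formaldehyde (as paraformaldehyde), C=O
Why: Proposed new method: deprotonation gives the lithium phosphonoacetate carbanion, tethered through O2, which reaches the rear of the C1–O bond of the erythro epoxide in a 5-exo-tet closure (the charge rests on the exocyclic P=O, so the enolendo restriction does not apply); inversion at C1 puts C15 on the side of O2 (trans-fused ring B) and frees O14 with retention, proton transfer from C15–H gives the anion of 13, and Horner–Wadsworth–Emmons olefination with formaldehyde installs C17. Attack at C3 is disfavoured because C3 is neopentyl-like next to quaternary C4 and, from the threo epoxide, would give a cis-fused lactone, while 6-endo attack at C14 is stereoelectronically poorer. The closest known reaction types are the intermolecular opening of epoxides by phosphonoacetate anions to α-phosphono-γ-lactones, the 5-exo cyclisation of epoxy malonates and epoxy nitriles, and the methylenation of α-phosphono lactones with formaldehyde.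

Step 11
Reactants: 14 (1R,2S,3R,4R,14R)-14-hydroxy-3,4-epoxycembra-7E,11E,15(17)-trien-16,2-olide
Product: 15 (1R,2S,3R,4R,14S)-14-acetoxy-3,4-epoxycembra-7E,11E,15(17)-trien-16,2-olide (target)
Conditions: PPh3, DIAD, AcOH, toluene, 0 °C → rt
Reagents that add atoms: acetic acid, CC(=O)O
Why: Mitsunobu reaction. The alkoxyphosphonium salt of the only free hydroxyl is displaced by acetate in an SN2 process, which inverts C14 from R to S and introduces the acetyl group in the same operation.

## Compound list

1 | (2E,6E)-farnesol | CC(C)=CCC/C(C)=C/CC/C(C)=C/CO | starting material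
2 | (2E,6E)-farnesyl tert-butyldimethylsilyl ether | CC(C)=CCC/C(C)=C/CC/C(C)=C/CO[Si](C)(C)C(C)(C)C | intermediate
3 | (2E,6E,10E)-12-[(tert-butyldimethylsilyl)oxy]-2,6,10-trimethyldodeca-2,6,10-trien-1-ol | OC/C(C)=C/CC/C(C)=C/CC/C(C)=C/CO[Si](C)(C)C(C)(C)C | intermediate
4 | (2E,6E,10E)-12-bromo-3,7,11-trimethyldodeca-2,6,10-trienyl tert-butyldimethylsilyl ether | BrC/C(C)=C/CC/C(C)=C/CC/C(C)=C/CO[Si](C)(C)C(C)(C)C | intermediate
5 | (2E,6E,10E)-3,7,11-trimethyltetradeca-2,6,10-trien-13-ynyl tert-butyldimethylsilyl ether | C#CC/C(C)=C/CC/C(C)=C/CC/C(C)=C/CO[Si](C)(C)C(C)(C)C | intermediate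
6 | (2E,6E,10E)-3,7,11-trimethyltetradeca-2,6,10-trien-13-yn-1-ol | C#CC/C(C)=C/CC/C(C)=C/CC/C(C)=C/CO | intermediate
7 | (2E,6E,10E)-3,7,11-trimethyltetradeca-2,6,10-trien-13-ynal | C#CC/C(C)=C/CC/C(C)=C/CC/C(C)=C/C=O | intermediate
8 | (2E,6E,10E,13E)-14-(dicyclohexylboranyl)-3,7,11-trimethyltetradeca-2,6,10,13-tetraenal | O=C/C=C(C)/CC/C=C(C)/CC/C=C(C)/C/C=C/B(C1CCCCC1)C1CCCCC1 | intermediate
9 | ethyl[(1E,4E,8E,12E)-5,9,13-trimethyl-14-oxotetradeca-1,4,8,12-tetraenyl]zinc | O=C/C=C(C)/CC/C=C(C)/CC/C=C(C)/C/C=C/[Zn]CC | intermediate
10 | (1S,2E,6E,10E,13E)-3,7,11-trimethylcyclotetradeca-2,6,10,13-tetraen-1-ol | O[C@H]1/C=C/C/C(C)=C/CC/C(C)=C/CC/C(C)=C/1 | intermediate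
11 | (1R,2S,3R,4R,14R)-1,14:3,4-bis-epoxy alcohol (cembrane numbering, 7E,11E) | O[C@H]2[C@H]3O[C@@H]3C/C(C)=C/CC/C(C)=C/CC[C@@]1(C)O[C@H]21 | intermediate
12 | O2-(diethylphosphonoacetyl) ester of 11 | CCOP(=O)(CC(=O)O[C@H]2[C@H]3O[C@@H]3C/C(C)=C/CC/C(C)=C/CC[C@@]1(C)O[C@H]21)OCC | intermediate
13 | α-(diethoxyphosphoryl) trans-lactone with 14R hydroxyl (C15 undefined) | CCOP(=O)(OCC)C1C(=O)O[C@H]2[C@H]1[C@H](O)C/C(C)=C/CC/C(C)=C/CC[C@@]1(C)O[C@H]21 | intermediate
14 | (1R,2S,3R,4R,14R)-14-hydroxy-3,4-epoxycembra-7E,11E,15(17)-trien-16,2-olide | C=C1C(=O)O[C@H]2[C@H]1[C@H](O)C/C(C)=C/CC/C(C)=C/CC[C@@]1(C)O[C@H]21 | intermediate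
15 | (1R,2S,3R,4R,14S)-14-acetoxy-3,4-epoxycembra-7E,11E,15(17)-trien-16,2-olide | C=C1C(=O)O[C@H]2[C@H]1[C@@H](OC(C)=O)C/C(C)=C/CC/C(C)=C/CC[C@@]1(C)O[C@H]21 | target

## Step count and least certain steps

Total steps: 11. Longest linear sequence: 11 (fully linear from 1).

**Step 10 (proposed new method).**
- The stabilised carbanion may open the epoxide too slowly. The ester could then be cleaved, the C3–C4 epoxide attacked, or the phosphoryl group transferred to the freed O14.
- Fallback, from 11 back to 14, uses known chemistry.
  - Hydroxyl-directed C-2-selective substitution of the epoxy alcohol with the lithium (trimethylsilylethynyl)trimethylaluminate complex gives the C1-(trimethylsilylethynyl) 2,14-diol F1, with inversion at C1.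
  - K2CO3 in MeOH gives the C1-ethynyl 2,14-diol F2.
  - Cyclocarbonylation of the homopropargylic alcohol (PdCl2, SnCl2, PPh3, CO, MeCN) gives 14. O2 is preferred because only it leads to the trans-fused lactone.

**Step 7 (key step).**
- Oligomerisation may compete with ring closure. The borane may partly reduce the enal, and a background unliganded addition would erode the facial selectivity.
- Fallback, from 6 back to 10.
  - Hydrozirconation with Cp2Zr(H)Cl followed by I2 gives the (E)-vinyl iodide alcohol F3.
  - MnO2 gives the iodo enal F4.
  - Nozaki–Hiyama–Kishi macrocyclisation (CrCl2, NiCl2 1 mol %, DMF/THF, high dilution) gives the racemic carbinol F5.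
  - MnO2 gives the cross-conjugated dienone F6.
  - Reduction with (R)-Me-CBS and catecholborane gives 10, the trisubstituted alkenyl group acting as the large substituent.

**Step 8.**
- Epoxidation of the trisubstituted alkene may be slow in the rate-mismatched sense. Facial selectivity may be incomplete inside the macrocycle, or titanium alkoxide may open the first-formed epoxy alcohol.
- Fallback, from 10 back to 11, relies first on substrate control and then on reagent control.
  - Ti(OiPr)4 and t-BuOOH (1 equiv) without tartrate epoxidise only the electron-rich C3=C4 under 1,3-allylic strain, giving the threo mono-epoxide F7.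
  - The remaining E-disubstituted alkene is then epoxidised in the matched Sharpless sense with D-(−)-DIPT to give 11.

**Step 11.**
- Elimination towards the C11–C14 diene or the C14=C1 dienoate may occur. The lactone carbonyl or the homoallylic alkene may participate, with loss of clean inversion. The phosphine may add to the methylene lactone.
- Fallback, from 14 back to 15, is inversion by redox.
  - Dess–Martin periodinane buffered with NaHCO3 gives the 14-ketone F8, which is used at once.
  - (R)-Me-CBS and catecholborane at −40 °C give the 14S alcohol F9.
  - Ac2O and pyridine give 15.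

## Further compounds

F1 | step 10 | C1-(trimethylsilylethynyl) 2,14-diol, configuration at C1, C2, C3, C4 and C14 as in 14 | O[C@H]2[C@H](C#C[Si](C)(C)C)[C@H](O)C/C(C)=C/CC/C(C)=C/CC[C@@]1(C)O[C@H]21
F2 | step 10 | C1-ethynyl 2,14-diol, configuration as in 14 | O[C@H]2[C@H](C#C)[C@H](O)C/C(C)=C/CC/C(C)=C/CC[C@@]1(C)O[C@H]21
F3 | step 7 | (2E,6E,10E,13E)-14-iodo-3,7,11-trimethyltetradeca-2,6,10,13-tetraen-1-ol | I/C=C/C/C(C)=C/CC/C(C)=C/CC/C(C)=C/CO
F4 | step 7 | (2E,6E,10E,13E)-14-iodo-3,7,11-trimethyltetradeca-2,6,10,13-tetraenal | I/C=C/C/C(C)=C/CC/C(C)=C/CC/C(C)=C/C=O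
F5 | step 7 | racemic (2E,6E,10E,13E)-3,7,11-trimethylcyclotetradeca-2,6,10,13-tetraen-1-ol | OC1/C=C/C/C(C)=C/CC/C(C)=C/CC/C(C)=C/1
F6 | step 7 | (2E,6E,10E,13E)-3,7,11-trimethylcyclotetradeca-2,6,10,13-tetraen-1-one | O=C1/C=C/C/C(C)=C/CC/C(C)=C/CC/C(C)=C/1
F7 | step 8 | (2S,3R,4R)-3,4-mono-epoxide of 10 (cembrane numbering) | O[C@H]2/C=C/C/C(C)=C/CC/C(C)=C/CC[C@@]1(C)O[C@H]21
F8 | step 11 | (1S,2S,3R,4R)-14-oxo-3,4-epoxycembra-7E,11E,15(17)-trien-16,2-olide | C=C1C(=O)O[C@H]2[C@H]1C(=O)C/C(C)=C/CC/C(C)=C/CC[C@@]1(C)O[C@H]21
F9 | step 11 | (1R,2S,3R,4R,14S)-14-hydroxy-3,4-epoxycembra-7E,11E,15(17)-trien-16,2-olide | C=C1C(=O)O[C@H]2[C@H]1[C@@H](O)C/C(C)=C/CC/C(C)=C/CC[C@@]1(C)O[C@H]21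
A1 | alternative 1 | C1–C2 seco compound: ethyl (Z)-2-(bromomethyl)enoate (C15–C17, C1), OTBS at C14 and C3–C4 epoxide in the target configuration, aldehyde at C2 | CCOC(=O)/C(CBr)=C/[C@@H](O[Si](C)(C)C(C)(C)C)C/C(C)=C/CC/C(C)=C/CC[C@@]1(C)O[C@@H]1C=O
A2 | alternative 2 | C11=C12 seco diene: complete lactone, epoxide and acetate in the target configuration, methallyl end at C12–C13, vinyl end at C11 | C=C1C(=O)O[C@@H]([C@H]1[C@@H](OC(C)=O)CC(C)=C)[C@H]1O[C@]1(C)CC/C=C(C)/CCC=C
A3 | alternative 3 | C14–C1 seco compound: 3-(bromomethyl)butenolide at C2 (target configuration at C2, C3 and C4), β,γ-unsaturated aldehyde at C14 | O=CC/C(C)=C/CC/C(C)=C/CC[C@@]1(C)O[C@@H]1[C@H]1OC(=O)C(CBr)=C1
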